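**Retrosynthetic overview**
- The target is reached by hydrogenolysis of two benzyl ethers (7-O and 5'-O) from a flavone whose ring A is already complete.
- Feature: ring A carries oxygen on C5, C6, C7 and C8, with C5–O and C8–O para to each other and C6–O/C7–O between them, which is the four-carbon oxygen pattern of squaric acid.
- Key disconnection C4a–C5: ring A is closed last, by thermal opening of a 4-(pyranon-6-yl)cyclobutenone to a dienylketene and six-electron closure onto pyranone C5 (carbinol carbon becomes C8, C–OBn C7, C–OMe C6, ketene carbon C5).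
- The cyclobutenone comes from dimethyl squarate and a 6-metalated 2-aryl-3-methoxy-4-pyranone; the carbinol is then O-methylated (C8–OMe) and the vinylogous C3 methoxy group exchanged for benzyloxy (later C7–OH).
- Ring C is bought as 3-hydroxy-4H-pyran-4-one and ring B (from 2,4-dimethoxybenzaldehyde) is joined to its C2 by Suzuki coupling; rings B and C are bought, ring A is formed last.

Key step: step 12

Remarks on the chemistry:
- Assumption: the target has no stereocenter; the cyclobutenone carbinols are made and used as racemates.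
- The carbinol oxygen goes through the key step as its methyl ether, because it is the C8 methoxy group of the target. This keeps a free alkoxide out of the alkoxide exchange, closes the butenolide side path of the ketene, and gives the 5-hydroxy-8-methoxy pattern directly instead of an air-sensitive 5,8-hydroquinone.
- Pyranone C6 is metalated by way of the 6-iodide, since direct lithiation could also occur at C5 or on ring B.

**Route**

Step 1
Reactants: 1 2,4-dimethoxybenzaldehyde
Product: 3 2,4-dimethoxyphenol, via 2,4-dimethoxyphenyl formate 2 (not isolated)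
Conditions: mCPBA, CH2Cl2, 0 to 25 °C; aq. NaHCO3 wash; then K2CO3 (cat.), MeOH, 25 °C
Reagents that add atoms: 3-chloroperbenzoic acid (mCPBA), O=C(OO)c1cccc(Cl)c1
Why: Baeyer–Villiger oxidation of an electron-rich benzaldehyde, in which the aryl group migrates because of its ortho and para methoxy groups, gives the aryl formate, and mild methanolysis releases the phenol.

Step 2
Reactants: 3 2,4-dimethoxyphenol
Product: 4 1-(benzyloxy)-2,4-dimethoxybenzene
Conditions: BnBr, K2CO3, DMF, 25 °C
Reagents that add atoms: benzyl bromide, BrCc1ccccc1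
Why: Williamson ether synthesis on the phenoxide; this benzyl ether is removed together with the second one in the last step.

Step 3
Reactants: 4 1-(benzyloxy)-2,4-dimethoxybenzene
Product: 5 1-(benzyloxy)-5-bromo-2,4-dimethoxybenzene
Conditions: NBS, MeCN, 0 °C, dark
Reagents that add atoms: N-bromosuccinimide, O=C1CCC(=O)N1Br
Why: Electrophilic aromatic bromination should go to C5, the only position that is para to one methoxy group and ortho to the other without being flanked by two substituents.

Step 4
Reactants: 5 1-(benzyloxy)-5-bromo-2,4-dimethoxybenzene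
Product: 6 2-[5-(benzyloxy)-2,4-dimethoxyphenyl]-4,4,5,5-tetramethyl-1,3,2-dioxaborolane
Conditions: B2pin2, Pd(dppf)Cl2 (3 mol%), KOAc, 1,4-dioxane, 90 °C
Reagents that add atoms: bis(pinacolato)diboron, CC1(C)OB(OC1(C)C)B1OC(C)(C)C(C)(C)O1
Why: Miyaura borylation of the aryl bromide; the ether groups are inert under these conditions.

Step 5
Reactants: 7 3-hydroxy-4H-pyran-4-one
Product: 8 3-hydroxy-2-iodo-4H-pyran-4-one
Conditions: I2, Na2CO3, H2O, 25 °C; then aq. HCl to pH 3
Reagents that add atoms: iodine, [I][I]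
Why: Electrophilic iodination of the enolic 3-hydroxypyranone at C2, the position ortho to the hydroxyl, as in the ortho-iodination of phenols.

Step 6
Reactants: 8 3-hydroxy-2-iodo-4H-pyran-4-one
Product: 9 2-iodo-3-methoxy-4H-pyran-4-one
Conditions: MeI, K2CO3, acetone, 56 °C
Reagents that add atoms: iodomethane, [CH3]I
Why: O-Alkylation (Williamson) of the acidic enolic hydroxyl.

Step 7
Reactants: 9 2-iodo-3-methoxy-4H-pyran-4-one; 6 2-[5-(benzyloxy)-2,4-dimethoxyphenyl]-4,4,5,5-tetramethyl-1,3,2-dioxaborolane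
Product: 10 2-[5-(benzyloxy)-2,4-dimethoxyphenyl]-3-methoxy-4H-pyran-4-one
Conditions: Pd(PPh3)4 (5 mol%), K3PO4, 1,4-dioxane/H2O 10:1, 80 °C
Reagents that add atoms: none
Why: Suzuki–Miyaura coupling; the carbon–iodine bond at the β-position of the pyranone enone inserts palladium easily, and phosphate is a mild enough base for the pyranone ring.

Step 8
Reactants: 10 2-[5-(benzyloxy)-2,4-dimethoxyphenyl]-3-methoxy-4H-pyran-4-one
Product: 12 2-[5-(benzyloxy)-2,4-dimethoxyphenyl]-6-iodo-3-methoxy-4H-pyran-4-one, via pyranon-6-ylzinc chloride 11 (not isolated)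
Conditions: TMPZnCl·LiCl (1.3 equiv; TMP = 2,2,6,6-tetramethylpiperidide), THF, 25 °C; then I2, THF, 0 °C
Reagents that add atoms: iodine, [I][I]
Why: Deprotonative zincation with the hindered zinc amide should take place at C6–H, the most acidic C–H because it lies next to the ring oxygen (the regiochemistry known for C2 of chromones with this base when no Lewis acid is added), and iodolysis of the carbon–zinc bond gives the iodide.

Step 9
Reactants: 12 2-[5-(benzyloxy)-2,4-dimethoxyphenyl]-6-iodo-3-methoxy-4H-pyran-4-one; 13 dimethyl squarate (3,4-dimethoxycyclobut-3-ene-1,2-dione)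
Product: 15 4-{6-[5-(benzyloxy)-2,4-dimethoxyphenyl]-5-methoxy-4-oxo-4H-pyran-2-yl}-4-hydroxy-2,3-dimethoxycyclobut-2-en-1-one (racemic), via pyranon-6-ylmagnesium chloride 14 (not isolated)
Conditions: i-PrMgCl·LiCl (1.05 equiv), THF, −78 °C; then added to 13 (1.5 equiv), THF, −78 °C; aq. NH4Cl
Reagents that add atoms: none
Why: Iodine–magnesium exchange of the electron-poor alkenyl iodide is fast at −78 °C, and the Grignard reagent should add 1,2 to one of the two equivalent carbonyl groups of the squarate (the standard entry to 4-hydroxycyclobutenones); the new carbinol centre forms as a racemate and is removed in step 12.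

Step 10
Reactants: 15 4-{6-[5-(benzyloxy)-2,4-dimethoxyphenyl]-5-methoxy-4-oxo-4H-pyran-2-yl}-4-hydroxy-2,3-dimethoxycyclobut-2-en-1-one (racemic)
Product: 16 4-{6-[5-(benzyloxy)-2,4-dimethoxyphenyl]-5-methoxy-4-oxo-4H-pyran-2-yl}-2,3,4-trimethoxycyclobut-2-en-1-one (racemic)
Conditions: MeI (10 equiv), Ag2O (3 equiv), 4 Å sieves, MeCN, 25 °C, dark
Reagents that add atoms: iodomethane, [CH3]I
Why: Purdie-type O-methylation of the tertiary cyclobutenol with Ag2O and MeI under non-basic conditions; this oxygen is the C8 methoxy group of the target.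

Step 11
Reactants: 16 4-{6-[5-(benzyloxy)-2,4-dimethoxyphenyl]-5-methoxy-4-oxo-4H-pyran-2-yl}-2,3,4-trimethoxycyclobut-2-en-1-one (racemic); 17 benzyl alcohol
Product: 18 3-(benzyloxy)-4-{6-[5-(benzyloxy)-2,4-dimethoxyphenyl]-5-methoxy-4-oxo-4H-pyran-2-yl}-2,4-dimethoxycyclobut-2-en-1-one (racemic)
Conditions: 17 (5 equiv), NaH (0.1 equiv), 4 Å sieves, THF, 0 to 25 °C
Reagents that add atoms: none
Why: Proposed new method: the C3 methoxy group is the only alkoxy group on the β-carbon of the enone (a vinylogous ester), so benzyl oxide should add there and the ring enolate should expel methoxide (addition–elimination), with the equilibrium driven by excess benzyl alcohol and uptake of methanol on the sieves; the closest known reactions are the base-mediated alkoxy exchange of squaric esters and of 3-alkoxycycloalk-2-enones.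

Step 12
Reactants: 18 3-(benzyloxy)-4-{6-[5-(benzyloxy)-2,4-dimethoxyphenyl]-5-methoxy-4-oxo-4H-pyran-2-yl}-2,4-dimethoxycyclobut-2-en-1-one (racemic)
Product: 21 7-(benzyloxy)-2-[5-(benzyloxy)-2,4-dimethoxyphenyl]-5-hydroxy-3,6,8-trimethoxy-4H-chromen-4-one, via dienylketene 19 (not isolated), via cyclohexadienone 20 (not isolated)
Conditions: degassed p-xylene (0.01 mol/L), 130 °C
Reagents that add atoms: none
Why: Heating opens the cyclobutenone by conrotatory four-electron ring opening between C1 and C4, and the C4 methoxy group, a donor, turns outward, so that the pyranonyl group ends cis to the ketene in dienylketene 19. The electrophilic ketene carbon then bonds to pyranone C5, the nucleophilic α-carbon of the vinylogous ester, in a disrotatory six-electron electrocyclization that forms C4a–C5 and closes the six-membered ring A as cyclohexadienone 20. The C4a hydrogen of 20 lies between two carbonyl groups and shifts to O5, which gives the aromatic ring with 5-OH, 6-OMe, 7-OBn and 8-OMe (C1 becomes C5, C2 C6, C3 C7, C4 C8). The closest known reaction is the Moore rearrangement of 4-aryl-, 4-heteroaryl- and 4-alkenyl-cyclobutenones that carry a 4-hydroxy, 4-alkoxy or 4-silyloxy group; the pyranonyl arm is a new substrate for it. The step needs inward rotation of the arm and closure at a single carbon: the outward preference of the oxygen donor secures the first, a ketene of the wrong geometry has no hydroxyl to trap it and can only close back to 18, and C5 is the only ring carbon next to the point of attachment. The racemic carbinol centre of 18 becomes the sp2 carbon C8 and the transient C4a centre of 20 is lost on tautomerisation, so no stereocenter remains.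

Step 13
Reactants: 21 7-(benzyloxy)-2-[5-(benzyloxy)-2,4-dimethoxyphenyl]-5-hydroxy-3,6,8-trimethoxy-4H-chromen-4-one
Product: 22 5,7-dihydroxy-2-(5-hydroxy-2,4-dimethoxyphenyl)-3,6,8-trimethoxy-4H-chromen-4-one
Conditions: H2 (1 atm), 10% Pd/C, EtOAc/MeOH, 25 °C
Reagents that add atoms: none
Why: Catalytic hydrogenolysis (O-debenzylation) of the two benzyl ethers; the tetrasubstituted C2–C3 double bond of the flavone should not be reduced under these conditions.

**Compound list**
1 | 2,4-dimethoxybenzaldehyde | COc1ccc(C=O)c(OC)c1 | starting material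
2 | 2,4-dimethoxyphenyl formate | COc1ccc(OC=O)c(OC)c1 | intermediate
3 | 2,4-dimethoxyphenol | COc1ccc(O)c(OC)c1 | intermediate
4 | 1-(benzyloxy)-2,4-dimethoxybenzene | COc1ccc(OCc2ccccc2)c(OC)c1 | intermediate
5 | 1-(benzyloxy)-5-bromo-2,4-dimethoxybenzene | COc1cc(OC)c(OCc2ccccc2)cc1Br | intermediate
6 | 2-[5-(benzyloxy)-2,4-dimethoxyphenyl]-4,4,5,5-tetramethyl-1,3,2-dioxaborolane | COc1cc(OC)c(OCc2ccccc2)cc1B1OC(C)(C)C(C)(C)O1 | intermediate
7 | 3-hydroxy-4H-pyran-4-one | O=c1ccocc1O | starting material
8 | 3-hydroxy-2-iodo-4H-pyran-4-one | O=c1ccoc(I)c1O | intermediate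
9 | 2-iodo-3-methoxy-4H-pyran-4-one | COc1c(I)occc1=O | intermediate
10 | 2-[5-(benzyloxy)-2,4-dimethoxyphenyl]-3-methoxy-4H-pyran-4-one | COc1cc(OC)c(-c2occc(=O)c2OC)cc1OCc1ccccc1 | intermediate
11 | {6-[5-(benzyloxy)-2,4-dimethoxyphenyl]-5-methoxy-4-oxo-4H-pyran-2-yl}zinc chloride | COc1cc(OC)c(-c2oc([Zn]Cl)cc(=O)c2OC)cc1OCc1ccccc1 | intermediate
12 | 2-[5-(benzyloxy)-2,4-dimethoxyphenyl]-6-iodo-3-methoxy-4H-pyran-4-one | COc1cc(OC)c(-c2oc(I)cc(=O)c2OC)cc1OCc1ccccc1 | intermediate
13 | dimethyl squarate (3,4-dimethoxycyclobut-3-ene-1,2-dione) | COC1=C(OC)C(=O)C1=O | starting material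
14 | {6-[5-(benzyloxy)-2,4-dimethoxyphenyl]-5-methoxy-4-oxo-4H-pyran-2-yl}magnesium chloride | COc1cc(OC)c(-c2oc([Mg]Cl)cc(=O)c2OC)cc1OCc1ccccc1 | intermediate
15 | 4-{6-[5-(benzyloxy)-2,4-dimethoxyphenyl]-5-methoxy-4-oxo-4H-pyran-2-yl}-4-hydroxy-2,3-dimethoxycyclobut-2-en-1-one (racemic) | COC1=C(OC)C(O)(c2cc(=O)c(OC)c(-c3cc(OCc4ccccc4)c(OC)cc3OC)o2)C1=O | intermediate
16 | 4-{6-[5-(benzyloxy)-2,4-dimethoxyphenyl]-5-methoxy-4-oxo-4H-pyran-2-yl}-2,3,4-trimethoxycyclobut-2-en-1-one (racemic) | COC1=C(OC)C(OC)(c2cc(=O)c(OC)c(-c3cc(OCc4ccccc4)c(OC)cc3OC)o2)C1=O | intermediate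
17 | benzyl alcohol | OCc1ccccc1 | starting material
18 | 3-(benzyloxy)-4-{6-[5-(benzyloxy)-2,4-dimethoxyphenyl]-5-methoxy-4-oxo-4H-pyran-2-yl}-2,4-dimethoxycyclobut-2-en-1-one (racemic) | COC1=C(OCc2ccccc2)C(OC)(c2cc(=O)c(OC)c(-c3cc(OCc4ccccc4)c(OC)cc3OC)o2)C1=O | intermediate
19 | (3Z)-3-(benzyloxy)-4-{6-[5-(benzyloxy)-2,4-dimethoxyphenyl]-5-methoxy-4-oxo-4H-pyran-2-yl}-2,4-dimethoxybuta-1,3-dien-1-one (dienylketene; pyranonyl group cis to C2 across C3=C4) | COC(=C=O)/C(OCc1ccccc1)=C(/OC)c1cc(=O)c(OC)c(-c2cc(OCc3ccccc3)c(OC)cc2OC)o1 | intermediate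
20 | 7-(benzyloxy)-2-[5-(benzyloxy)-2,4-dimethoxyphenyl]-3,6,8-trimethoxy-4aH-chromene-4,5-dione (racemic at C4a; keto tautomer of 21) | COC1=C(OCc2ccccc2)C(OC)=C2OC(-c3cc(OCc4ccccc4)c(OC)cc3OC)=C(OC)C(=O)C2C1=O | intermediate
21 | 7-(benzyloxy)-2-[5-(benzyloxy)-2,4-dimethoxyphenyl]-5-hydroxy-3,6,8-trimethoxy-4H-chromen-4-one | COc1cc(OC)c(-c2oc3c(OC)c(OCc4ccccc4)c(OC)c(O)c3c(=O)c2OC)cc1OCc1ccccc1 | intermediate
22 | 5,7-dihydroxy-2-(5-hydroxy-2,4-dimethoxyphenyl)-3,6,8-trimethoxy-4H-chromen-4-one | COc1cc(OC)c(-c2oc3c(OC)c(O)c(OC)c(O)c3c(=O)c2OC)cc1O | target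

**Step count**
Total steps: 13. Longest linear sequence: 11 steps (steps 1–4 and 7–13, from 2,4-dimethoxybenzaldehyde).

**Steps most likely to fail**

Step 11 (alkoxy exchange, proposed new method).
- What may go wrong: benzyl oxide may attack the strained ring carbonyl or the pyranone ring instead of C3, with cleavage of the four-membered ring or of the pyranone, or the exchange may stall at equilibrium.
- Fallback (known chemistry): it sets out from 12, 13 and 17 and comes back to the route at 18.
- Base-catalysed alkoxy exchange of 13 (used in excess) with one equivalent of 17 (Et3N cat., CH2Cl2) should give the mixed ester 3-(benzyloxy)-4-methoxycyclobut-3-ene-1,2-dione F1.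
- Grignard reagent 14, made from 12 as in step 9, should add to either carbonyl group of F1 with little preference. This should give 3-(benzyloxy)-4-{6-[5-(benzyloxy)-2,4-dimethoxyphenyl]-5-methoxy-4-oxo-4H-pyran-2-yl}-4-hydroxy-2-methoxycyclobut-2-en-1-one F2 together with its regioisomer 2-(benzyloxy)-4-{6-[5-(benzyloxy)-2,4-dimethoxyphenyl]-5-methoxy-4-oxo-4H-pyran-2-yl}-4-hydroxy-3-methoxycyclobut-2-en-1-one F3.
- The two are separated by chromatography, and F2 is methylated with MeI and Ag2O as in step 10 to give 18.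

Step 12 (key step).
- What may go wrong: the dienylketene may close only slowly on the electron-poor double bond of the pyranone and be lost to intermolecular ketene reactions before ring A forms.
- Fallback: ring A is not built but taken from a phloroglucinol ketone; the fallback sets out from 5 and comes back to the route at the target 22.
- Bromine–lithium exchange of 5 and carboxylation (n-BuLi, THF, −78 °C; CO2) should give 5-(benzyloxy)-2,4-dimethoxybenzoic acid F4, and dicyclohexylcarbodiimide in CH2Cl2 should give 5-(benzyloxy)-2,4-dimethoxybenzoic anhydride F5.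
- Allan–Robinson condensation of commercial 2-methoxy-1-(2,4,6-trihydroxyphenyl)ethan-1-one with F5 and the potassium salt of F4 (170 °C; then KOH, aq. MeOH) should give 2-[5-(benzyloxy)-2,4-dimethoxyphenyl]-5,7-dihydroxy-3-methoxy-4H-chromen-4-one F6.
- NBS (2 equiv, DMF, 0 °C) should brominate the two phloroglucinol-type positions to give 2-[5-(benzyloxy)-2,4-dimethoxyphenyl]-6,8-dibromo-5,7-dihydroxy-3-methoxy-4H-chromen-4-one F7.
- Copper-mediated methoxylation (NaOMe, CuBr, DMF/MeOH, 110 °C) should give 2-[5-(benzyloxy)-2,4-dimethoxyphenyl]-5,7-dihydroxy-3,6,8-trimethoxy-4H-chromen-4-one F8, and hydrogenolysis as in step 13 should give 22.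

Step 9 (pyranonyl Grignard addition).
- What may go wrong: the magnesiated pyranone may add to a second pyranone molecule, or the exchange reagent may attack the pyranone, before the squarate is reached.
- Fallback: it sets out from 10 and comes back to the route at 15.
- The zinc reagent 11, formed as in step 8 and not quenched with iodine, is stable at room temperature and does not attack pyranones. It would be added directly to 13 in the presence of MgCl2 (THF, 0 to 25 °C), a Lewis acid-promoted addition of an organozinc halide to a highly electrophilic ketone, to give 15 after aqueous NH4Cl work-up.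
- The detour through iodide 12 is dropped and no new compound is made (F0).

**Further compounds**
F1 | step 11 | 3-(benzyloxy)-4-methoxycyclobut-3-ene-1,2-dione | COC1=C(OCc2ccccc2)C(=O)C1=O
F2 | step 11 | 3-(benzyloxy)-4-{6-[5-(benzyloxy)-2,4-dimethoxyphenyl]-5-methoxy-4-oxo-4H-pyran-2-yl}-4-hydroxy-2-methoxycyclobut-2-en-1-one (racemic) | COC1=C(OCc2ccccc2)C(O)(c2cc(=O)c(OC)c(-c3cc(OCc4ccccc4)c(OC)cc3OC)o2)C1=O
F3 | step 11 | 2-(benzyloxy)-4-{6-[5-(benzyloxy)-2,4-dimethoxyphenyl]-5-methoxy-4-oxo-4H-pyran-2-yl}-4-hydroxy-3-methoxycyclobut-2-en-1-one (racemic) | COC1=C(OCc2ccccc2)C(=O)C1(O)c1cc(=O)c(OC)c(-c2cc(OCc3ccccc3)c(OC)cc2OC)o1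
F4 | step 12 | 5-(benzyloxy)-2,4-dimethoxybenzoic acid | COc1cc(OC)c(C(=O)O)cc1OCc1ccccc1
F5 | step 12 | 5-(benzyloxy)-2,4-dimethoxybenzoic anhydride | COc1cc(OC)c(C(=O)OC(=O)c2cc(OCc3ccccc3)c(OC)cc2OC)cc1OCc1ccccc1
F6 | step 12 | 2-[5-(benzyloxy)-2,4-dimethoxyphenyl]-5,7-dihydroxy-3-methoxy-4H-chromen-4-one | COc1cc(OC)c(-c2oc3cc(O)cc(O)c3c(=O)c2OC)cc1OCc1ccccc1
F7 | step 12 | 2-[5-(benzyloxy)-2,4-dimethoxyphenyl]-6,8-dibromo-5,7-dihydroxy-3-methoxy-4H-chromen-4-one | COc1cc(OC)c(-c2oc3c(Br)c(O)c(Br)c(O)c3c(=O)c2OC)cc1OCc1ccccc1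
F8 | step 12 | 2-[5-(benzyloxy)-2,4-dimethoxyphenyl]-5,7-dihydroxy-3,6,8-trimethoxy-4H-chromen-4-one | COc1cc(OC)c(-c2oc3c(OC)c(O)c(OC)c(O)c3c(=O)c2OC)cc1OCc1ccccc1
F0 | step 9 | none | none
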